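The indole is opened at its C2=C3 bond: C3 is read as the carbonyl carbon of an aryl oxazol-5-yl ketone and C2 as the formyl carbon on the aniline nitrogen N1, two electrophilic carbons held ortho on the fully substituted benzene ring. A titanium-mediated reductive coupling should join them and close the five-membered ring of the indole in a single late operation, with the bromine, the methoxy group, the oxazole and the bromopyrrole already in place. The precursor, formamide 17, arises from addition of a nitroaryl magnesium reagent to an oxazole-5-carbaldehyde, oxidation, nitro reduction and N-formylation; the pyrrole unit is bought already brominated at C5.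

Key step: step 11

Remark: SEM stands for the [2-(trimethylsilyl)ethoxy]methyl group on the pyrrole nitrogen. The target has no stereocentre; carbinol 14 is racemic and its stereocentre is removed in step 8. 5-Bromo-1H-pyrrole-2-carboxylic acid and ethyl 2-chloro-3-oxopropanoate are assumed to be catalogue compounds.

Step 1
Reactants: 1 2-methoxy-6-nitroaniline
Product: 2 4-bromo-2-methoxy-6-nitroaniline
Conditions: NBS, MeCN, 0 °C → rt
Reagents that add atoms: N-bromosuccinimide, O=C1CCC(=O)N1Br
Why: Electrophilic aromatic bromination is steered by the amino group to its only free para position, which is also meta to the nitro group, so one monobromide is expected.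

Step 2
Reactants: 2 4-bromo-2-methoxy-6-nitroaniline
Product: 4 5-bromo-2-iodo-1-methoxy-3-nitrobenzene, via arenediazonium hydrogensulfate 3 (not isolated)
Conditions: NaNO2, H2SO4/AcOH, 0–5 °C; then KI, H2O, 0 °C → rt
Reagents that add atoms: potassium iodide, [K+].[I-]; sodium nitrite, [Na+].[O-]N=O (its nitrogen stays only in 3); sulfuric acid, OS(=O)(=O)O (counter-ion of 3 only)
Why: Diazotisation of the weakly basic nitroaniline in strong acid followed by iodide displacement (Sandmeyer-type iodination, no copper needed) should replace NH2 by iodine without touching the bromide, the ether or the nitro group.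

Step 3
Reactants: 5 5-bromo-1H-pyrrole-2-carboxylic acid
Product: 7 5-bromo-1H-pyrrole-2-carboxamide, via acyl imidazolide 6 (not isolated)
Conditions: 1,1'-carbonyldiimidazole (CDI), THF, rt; then aq. NH3, 0 °C → rt
Reagents that add atoms: ammonia, N; 1,1'-carbonyldiimidazole, O=C(n1ccnc1)n1ccnc1 (its imidazolyl group stays only in 6)
Why: Activation of the acid as its acyl imidazolide and aminolysis with ammonia is a standard primary amide synthesis that leaves the pyrrole C–Br bond alone.

Step 4
Reactants: 7 5-bromo-1H-pyrrole-2-carboxamide; 8 ethyl 2-chloro-3-oxopropanoate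
Product: 9 ethyl 2-(5-bromo-1H-pyrrol-2-yl)-1,3-oxazole-5-carboxylate
Conditions: 8 (3 equiv), 1,4-dioxane, 4 Å molecular sieves, 100 °C
Reagents that add atoms: none
Why: Blümlein–Lewy oxazole synthesis, in which the amide oxygen displaces chloride at the carbon bearing the ester and the nitrogen condenses with the formyl group, so the ester can only end at oxazole C5 and the pyrrole at C2.

Step 5
Reactants: 9 ethyl 2-(5-bromo-1H-pyrrol-2-yl)-1,3-oxazole-5-carboxylate
Product: 11 ethyl 2-(5-bromo-1-SEM-1H-pyrrol-2-yl)-1,3-oxazole-5-carboxylate, via sodium pyrrolide 10 (not isolated)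
Conditions: NaH, DMF, 0 °C; then SEMCl, 0 °C → rt
Reagents that add atoms: 2-(trimethylsilyl)ethoxymethyl chloride (SEMCl), C[Si](C)(C)CCOCCl; sodium hydride, [Na+].[H-] (its sodium stays only in 10)
Why: The pyrrole N–H is the only acidic site, so deprotonation and SN2 N-alkylation with SEMCl should mask it before the organomagnesium step.

Step 6
Reactants: 11 ethyl 2-(5-bromo-1-SEM-1H-pyrrol-2-yl)-1,3-oxazole-5-carboxylate
Product: 12 2-(5-bromo-1-SEM-1H-pyrrol-2-yl)-1,3-oxazole-5-carbaldehyde
Conditions: i-Bu2AlH (1.2 equiv), CH2Cl2, −78 °C; MeOH, then aq. KNaC4H4O6 (Rochelle salt)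
Reagents that add atoms: none
Why: Partial reduction of an ester by one hydride equivalent at low temperature, where the aluminium hemiacetal survives until the quench, is a standard route to oxazole aldehydes and spares the C–Br bond and the SEM group.

Step 7
Reactants: 4 5-bromo-2-iodo-1-methoxy-3-nitrobenzene; 12 2-(5-bromo-1-SEM-1H-pyrrol-2-yl)-1,3-oxazole-5-carbaldehyde
Product: 14 (4-bromo-2-methoxy-6-nitrophenyl)[2-(5-bromo-1-SEM-1H-pyrrol-2-yl)-1,3-oxazol-5-yl]methanol (racemic), via arylmagnesium chloride 13 (not isolated)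
Conditions: 4 (1.3 equiv), PhMgCl (1.2 equiv), THF, −40 °C; then 12, −40 → −20 °C; aq. NH4Cl
Reagents that add atoms: phenylmagnesium chloride, Cl[Mg]c1ccccc1 (its MgCl stays only in 13)
Why: Iodine–magnesium exchange is fast for an aryl iodide flanked by nitro and methoxy groups, which also chelate and stabilise the arylmagnesium at −40 °C, and its 1,2-addition to the non-enolisable aldehyde should give the racemic carbinol while neither C–Br bond exchanges.

Step 8
Reactants: 14 (4-bromo-2-methoxy-6-nitrophenyl)[2-(5-bromo-1-SEM-1H-pyrrol-2-yl)-1,3-oxazol-5-yl]methanol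
Product: 15 (4-bromo-2-methoxy-6-nitrophenyl)[2-(5-bromo-1-SEM-1H-pyrrol-2-yl)-1,3-oxazol-5-yl]methanone
Conditions: Dess–Martin periodinane, CH2Cl2, rt
Reagents that add atoms: none
Why: Dess–Martin oxidation of a doubly activated secondary carbinol is reliable even next to a di-ortho-substituted arene and does not attack the bromopyrrole.

Step 9
Reactants: 15 (4-bromo-2-methoxy-6-nitrophenyl)[2-(5-bromo-1-SEM-1H-pyrrol-2-yl)-1,3-oxazol-5-yl]methanone
Product: 16 (2-amino-4-bromo-6-methoxyphenyl)[2-(5-bromo-1-SEM-1H-pyrrol-2-yl)-1,3-oxazol-5-yl]methanone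
Conditions: Fe powder, NH4Cl, EtOH/H2O (4:1), 75 °C
Reagents that add atoms: none
Why: Iron-mediated nitro reduction (Béchamp type) is chemoselective for NO2 over aryl bromides and diaryl ketones, and any 2,1-benzisoxazole formed from the hydroxylamine stage and the ketone should be cleaved by the same reagent to the amino ketone.

Step 10
Reactants: 16 (2-amino-4-bromo-6-methoxyphenyl)[2-(5-bromo-1-SEM-1H-pyrrol-2-yl)-1,3-oxazol-5-yl]methanone
Product: 17 N-{5-bromo-3-methoxy-2-[2-(5-bromo-1-SEM-1H-pyrrol-2-yl)-1,3-oxazole-5-carbonyl]phenyl}formamide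
Conditions: HCO2H/Ac2O (premixed, 55 °C), then 16, THF, 0 °C → rt
Reagents that add atoms: formic acid, O=CO (transferred as acetic formic anhydride, CC(=O)OC=O)
Why: N-Formylation with the mixed anhydride transfers the more electrophilic formyl group selectively, even to an aniline deactivated by hydrogen bonding to the ortho ketone.

Step 11
Reactants: 17 N-{5-bromo-3-methoxy-2-[2-(5-bromo-1-SEM-1H-pyrrol-2-yl)-1,3-oxazole-5-carbonyl]phenyl}formamide
Product: 18 6-bromo-3-[2-(5-bromo-1-SEM-1H-pyrrol-2-yl)-1,3-oxazol-5-yl]-4-methoxy-1H-indole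
Conditions: TiCl3 (3 equiv), Zn dust (6 equiv), THF, reflux; 17 added slowly (final 0.02 M)
Reagents that add atoms: none
Why: Low-valent titanium made from TiCl3 and Zn should transfer an electron to the aryl oxazolyl ketone, and the titanium-bound ketyl carbon (future C3) should add to the neighbouring formamide carbonyl (future C2) to give a titanium-bridged 2,3-dioxygenated indoline that is deoxygenated to the C2=C3 double bond as in a McMurry olefination. The closest known reaction type is the Fürstner indole synthesis, the reductive oxo-amide coupling of N-acyl 2-aminoaryl ketones, in which N-formyl substrates give 2-unsubstituted indoles. The five-membered ring (N1, C2, C3, C3a, C7a) closes in a 5-exo-trig mode, the attacked formyl C=O lying outside the new ring. No stereocentre arises because both coupled carbons end up sp2. The step needs chemoselectivity for the intramolecular ketone–amide coupling over intermolecular pinacol coupling, over reduction of the ketone alone and over cleavage of the two C–Br bonds; the ortho arrangement that lets both carbonyl oxygens bind one titanium centre, slow addition at high dilution and the mild TiCl3/Zn couple should secure it. Because the benzene ring arrives fully substituted, the cyclisation has only one possible orientation.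

Step 12
Reactants: 18 6-bromo-3-[2-(5-bromo-1-SEM-1H-pyrrol-2-yl)-1,3-oxazol-5-yl]-4-methoxy-1H-indole
Product: 19 6-bromo-3-[2-(5-bromo-1H-pyrrol-2-yl)-1,3-oxazol-5-yl]-4-methoxy-1H-indole
Conditions: n-Bu4NF (1 M in THF, 5 equiv), THF, 65 °C; aq. work-up
Reagents that add atoms: none
Why: Fluoride attacks silicon, β-elimination releases ethene and the N-CH2-O anion loses formaldehyde (standard SEM cleavage), which the indole, the oxazole, the aryl ether and both C–Br bonds should tolerate.

Compound list
1 | 2-methoxy-6-nitroaniline | COc1cccc([N+](=O)[O-])c1N | starting material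
2 | 4-bromo-2-methoxy-6-nitroaniline | COc1cc(Br)cc([N+](=O)[O-])c1N | intermediate
3 | 4-bromo-2-methoxy-6-nitrobenzenediazonium hydrogensulfate | COc1cc(Br)cc([N+](=O)[O-])c1[N+]#N.OS(=O)(=O)[O-] | intermediate (not isolated)
4 | 5-bromo-2-iodo-1-methoxy-3-nitrobenzene | COc1cc(Br)cc([N+](=O)[O-])c1I | intermediate
5 | 5-bromo-1H-pyrrole-2-carboxylic acid | OC(=O)c1ccc(Br)[nH]1 | starting material
6 | (5-bromo-1H-pyrrol-2-yl)(1H-imidazol-1-yl)methanone | O=C(c1ccc(Br)[nH]1)n1ccnc1 | intermediate (not isolated)
7 | 5-bromo-1H-pyrrole-2-carboxamide | NC(=O)c1ccc(Br)[nH]1 | intermediate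
8 | ethyl 2-chloro-3-oxopropanoate (racemic, largely enolised) | CCOC(=O)C(Cl)C=O | starting material
9 | ethyl 2-(5-bromo-1H-pyrrol-2-yl)-1,3-oxazole-5-carboxylate | CCOC(=O)c1cnc(-c2ccc(Br)[nH]2)o1 | intermediate
10 | sodium salt of 9 (N-sodio pyrrolide) | CCOC(=O)c1cnc(-c2ccc(Br)[n-]2)o1.[Na+] | intermediate (not isolated)
11 | ethyl 2-(5-bromo-1-{[2-(trimethylsilyl)ethoxy]methyl}-1H-pyrrol-2-yl)-1,3-oxazole-5-carboxylate | CCOC(=O)c1cnc(-c2ccc(Br)n2COCC[Si](C)(C)C)o1 | intermediate
12 | 2-(5-bromo-1-{[2-(trimethylsilyl)ethoxy]methyl}-1H-pyrrol-2-yl)-1,3-oxazole-5-carbaldehyde | O=Cc1cnc(-c2ccc(Br)n2COCC[Si](C)(C)C)o1 | intermediate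
13 | (4-bromo-2-methoxy-6-nitrophenyl)magnesium chloride | COc1cc(Br)cc([N+](=O)[O-])c1[Mg]Cl | intermediate (not isolated)
14 | (4-bromo-2-methoxy-6-nitrophenyl)[2-(5-bromo-1-SEM-1H-pyrrol-2-yl)-1,3-oxazol-5-yl]methanol, racemic | COc1cc(Br)cc([N+](=O)[O-])c1C(O)c1cnc(-c2ccc(Br)n2COCC[Si](C)(C)C)o1 | intermediate
15 | (4-bromo-2-methoxy-6-nitrophenyl)[2-(5-bromo-1-SEM-1H-pyrrol-2-yl)-1,3-oxazol-5-yl]methanone | COc1cc(Br)cc([N+](=O)[O-])c1C(=O)c1cnc(-c2ccc(Br)n2COCC[Si](C)(C)C)o1 | intermediate
16 | (2-amino-4-bromo-6-methoxyphenyl)[2-(5-bromo-1-SEM-1H-pyrrol-2-yl)-1,3-oxazol-5-yl]methanone | COc1cc(Br)cc(N)c1C(=O)c1cnc(-c2ccc(Br)n2COCC[Si](C)(C)C)o1 | intermediate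
17 | N-{5-bromo-3-methoxy-2-[2-(5-bromo-1-SEM-1H-pyrrol-2-yl)-1,3-oxazole-5-carbonyl]phenyl}formamide | O=CNc1cc(Br)cc(OC)c1C(=O)c1cnc(-c2ccc(Br)n2COCC[Si](C)(C)C)o1 | intermediate
18 | 6-bromo-3-[2-(5-bromo-1-SEM-1H-pyrrol-2-yl)-1,3-oxazol-5-yl]-4-methoxy-1H-indole | COc1cc(Br)cc2[nH]cc(-c3cnc(-c4ccc(Br)n4COCC[Si](C)(C)C)o3)c12 | intermediate
19 | 6-bromo-3-[2-(5-bromo-1H-pyrrol-2-yl)-1,3-oxazol-5-yl]-4-methoxy-1H-indole | COc1cc(Br)cc2[nH]cc(-c3cnc(-c4ccc(Br)[nH]4)o3)c12 | target

Total step count: 12. Longest linear sequence: 10 steps (steps 3 to 12, from 5).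

Steps most likely to fail

Step 11. The reductant may cleave the C–Br bonds, reduce the ketone alone, or couple two ketones intermolecularly before the ring closes. The fallback sets out from amino ketone 16. A Wittig reaction with Ph3P=CHOMe, made from (methoxymethyl)triphenylphosphonium chloride and KOt-Bu in THF, should give the enol ether 5-bromo-3-methoxy-2-{2-methoxy-1-[2-(5-bromo-1-SEM-1H-pyrrol-2-yl)-1,3-oxazol-5-yl]ethenyl}aniline F1 as an E/Z mixture. Catalytic pyridinium p-toluenesulfonate in warm toluene should then let the amino group add to the protonated enol ether and expel methanol; this closes the ring at N1–C2 instead and is mild enough for the SEM group. Both alkene isomers converge, and the sequence returns to the route at 18.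

Step 4. The weakly nucleophilic amide may convert slowly, and the hot, HCl-releasing medium may cause loss or migration of the pyrrole bromine. The fallback sets out from acid 5. Amide coupling (EDC·HCl, HOBt, i-Pr2NEt, DMF) with racemic ethyl 3-amino-2-hydroxypropanoate hydrochloride should give ethyl 3-[(5-bromo-1H-pyrrole-2-carbonyl)amino]-2-hydroxypropanoate F2. Dess–Martin oxidation should then give the keto amide ethyl 3-[(5-bromo-1H-pyrrole-2-carbonyl)amino]-2-oxopropanoate F3. Robinson–Gabriel cyclodehydration with PPh3, I2 and Et3N in CH2Cl2 closes the oxazole with the ester at C5 under non-acidic conditions. This returns to the route at 9 and bypasses 7 and 8.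

Step 6. The aluminium hemiacetal may collapse before the quench, so that reduction runs on past the aldehyde. The fallback sets out from ester 11. Exhaustive reduction with NaBH4/CaCl2 in EtOH/THF should give the primary alcohol [2-(5-bromo-1-SEM-1H-pyrrol-2-yl)-1,3-oxazol-5-yl]methanol F4. Oxidation of this heteroaryl carbinol with MnO2 in CH2Cl2 stops at the aldehyde and returns to the route at 12.

Further compounds
F1 | step 11 | 5-bromo-3-methoxy-2-{2-methoxy-1-[2-(5-bromo-1-SEM-1H-pyrrol-2-yl)-1,3-oxazol-5-yl]ethenyl}aniline (E/Z mixture) | COC=C(c1cnc(-c2ccc(Br)n2COCC[Si](C)(C)C)o1)c1c(N)cc(Br)cc1OC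
F2 | step 4 | ethyl 3-[(5-bromo-1H-pyrrole-2-carbonyl)amino]-2-hydroxypropanoate (racemic) | CCOC(=O)C(O)CNC(=O)c1ccc(Br)[nH]1
F3 | step 4 | ethyl 3-[(5-bromo-1H-pyrrole-2-carbonyl)amino]-2-oxopropanoate | CCOC(=O)C(=O)CNC(=O)c1ccc(Br)[nH]1
F4 | step 6 | [2-(5-bromo-1-SEM-1H-pyrrol-2-yl)-1,3-oxazol-5-yl]methanol | OCc1cnc(-c2ccc(Br)n2COCC[Si](C)(C)C)o1
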